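Abbreviations: TBDPS = tert-butyldiphenylsilyl, TIPS = triisopropylsilyl, MOM = methoxymethyl. C4a–C8a and primed locants follow chromone numbering (primed = aromatic unit, ring B); "O2, O5, O6" are sugar locants of the galactose-derived chain.

## Analysis of the target

The target joins two 2-(2-phenylethyl)chromone units through one ether oxygen. Ring B is a fully aromatic 7′-hydroxychromone, while the carbocycle of the other unit (ring A, C5–C8) is saturated and carries four contiguous oxygenated stereocentres. These are (5S,6S,7R,8S): the C5 aryloxy group is trans to O6, O6 and O7 are cis, and O7 and O8 are trans. This is the pattern of C2–C5 of D-galactose when C1 and C6 of the sugar become C4a and C8a. The pyranone fused to ring A is a vinylogous ester in which C8a carries the ring oxygen O1 and C4a carries the C4 carbonyl. The synthesis rests on this feature, because exactly this unit results when an acylketene adds across an enol ether double bond C8a(OR)=C4a. The C5–O–C6′ bond is a secondary alkyl aryl ether placed β to C4 (through C4a), so any intermediate with an sp3 C4a next to a carbonyl or enolate can expel the aryloxide, and strong acid can ionise it, after which ring A aromatises. Ring B is reactive too: its carbonyl accepts hard carbon nucleophiles and metal alkylidenes, and its 2-CH2 group is vinylogously acidic. The difficulty is therefore the order of events, which must reconcile four stereocentres, an elimination-prone aryl ether, two pyranones, and a final product with one free phenol and three free alcohols.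

## Retrosynthetic reasoning

29 ⇒ 28. The four hydroxyl groups are masked as acetals: O6/O7 (cis) as one isopropylidene ketal, O8 and the phenolic O7′ as MOM ethers. Only acetal C–O bonds are cut. The gain is that 28 has no O–H group that could acylate a ketene and that a single hydrolysis ends the synthesis. That hydrolysis must remove three acetals without ionising the C5–O bond.

28 ⇒ 23 + 25. The pyranone of ring A is opened at C4–C4a and O1–C8a. This pair of bonds adds the whole O1/C2–C4 segment, with its phenylethyl arm, to a carbocycle that already holds all four stereocentres. C4a reacts as an enol ether carbon and never as the α-carbon of an enolate. Cuts inside the carbocycle would instead require stereocentres to be made next to a finished pyranone. In the forward direction 25 is the source of acylketene 26, which must add to 23 with C4a at the ketene carbon to give ketal 27. Ketal 27 must then lose the C8a methoxy group and not the C5 aryloxy group.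

25 ⇒ 24. The CH2–CH2 bond of the phenylethyl arm is cut at the benzylic carbon. Forward, the γ-carbon of the extended enolate of 24 is benzylated in one step.

23 ⇒ 22. The C4a=C8a double bond is cut by retro-metathesis, each carbon receiving a terminal methylene. The acyclic diene 22 contains the enol ether as a 2-methoxy-1-alkene. Ring closure by metathesis fixes the double bond toward C4a without a C8a ketone or enolate ever existing, either of which would eject the C5 aryloxide. The forward reaction must close a six-membered ring between a vinyl group and a 1,1-disubstituted enol ether.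

22 ⇒ 14 + 21. The C5–O(aryl) bond is cut with the oxygen assigned to ring B. Ring B enters as phenol 21, and the sugar-derived oxygen at C5 leaves as the carbonate of 14. The ether is made at this late point for two reasons. First, ring B cannot pass through the two methylenations that build the diene, since phosphorus ylides and titanium methylidenes attack a chromone carbonyl and deprotonate its 2-CH2 group. Second, at this stage the C5 carbinol is a vinyl carbinol, so the ether can be formed by rhodium-catalysed allylic substitution with an oxygen nucleophile, which avoids an aryl halide coupling at a hindered secondary alcohol. The forward step must give the branched ether with net retention.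

21 ⇒ 19 ⇒ 18 ⇒ 15 + 16. The C6′–O bond is traced to the C–Br bond of 19 (borylation to 20, then oxidation), the MOM ether to phenol 18, and the pyranone of ring B to diketone 17. Diketone 17 arises by Claisen condensation of 15 with 16 (C2′–C3′) and cyclodehydration (O1′–C2′). The bromine of 15 marks C6′ from the outset, so ring B poses no regiochemical question.

14 ⇒ 13 ⇒ 12 ⇒ 11. The carbonate comes from alcohol 13, which is stored as the TIPS ether 12. The enol ether carbon of 12 is traced to the ester carbonyl of 11 by cutting C=CH2 (carbonyl methylenation). The ester is the only carbonyl group of 11, so chemoselectivity is not in question. The silyl ether at the future C5 oxygen survives this step and is later removed under basic conditions that spare the enol ether.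

11 ⇒ 10 ⇒ 8 ⇒ 7 ⇒ 6. The ester carbon is C6 of the sugar chain, reached from acid 10, from alcohol 8 through aldehyde 9, and from silyl ether 7. The future C8 oxygen is O5 of the chain; it is free in 6 and is capped at once as the MOM ether 7.

6 ⇒ 5 ⇒ 4 ⇒ 3 ⇒ 2 ⇒ 1. The vinyl group of 6 is cut at C=C (Wittig methylenation of lactol 5), the same operation that opens the pyranose ring and releases O5. Lactol 5 comes from thioglycoside 4. The groups of 4 are placed in turn on the galacto-configured tetraol 1: O6 as a bulky silyl ether (2), the cis-diol O3/O4 as the acetonide that stays to the end (3), and O2 as the temporary TIPS ether (4). C2–C5 of 1 are C5–C8 of 29, so no stereocentre is created anywhere in the route.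

## Alternatives that were turned down

Alternative 1: Ring A is traced back to a benzene ring. The key step is an oxidative dearomatisation of the all-aromatic diaryl ether A2 (5-aryloxy-8-hydroxychromone with free 7′-OH) by PhI(OAc)2, a trivalent iodine oxidant. The 7′-hydroxyl adds to C5, para to the oxidised C8 oxygen, so C5 becomes the spiro carbon of a benzodioxole and ring A a cross-conjugated dienone, A1. In its favour, A2 is assembled by robust aromatic chemistry (two chromone syntheses and a diaryl ether formation). The C5–O–C6′ link is then never made at a hindered sp3 carbon, and A1 is reached in far fewer steps than 23. On these points it is stronger than the chosen route. Against it, A1 is racemic at the spiro carbon, and everything that matters comes after the key step. The C6=C7 bond must be cis-dihydroxylated on one face, the C8 ketone reduced to the 7,8-trans alcohol, and the ketal opened by reductive cleavage of C5–O7′ only, with hydride delivered to one face of C5. That is four stereocentres set by substrate control on a nearly flat dienone that readily re-aromatises. The chosen strategy offers instead four stereocentres fixed from the chiral pool and only an acetal hydrolysis after the key step.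

Alternative 2: The C5–C6 and O–C5 bonds are made together. Rh2(OAc)4 turns a diazo group at C5 (released from a tosylhydrazone) into a carbene, the oxygen of a C8 aryl ether captures it, and the cyclic oxonium ylide undergoes a [2,3]-shift across a (Z)-vinylsilane. The five-membered ylide ring expands to the carbocycle A3, a trans-5-aryloxy-6-silyl-5,6-dihydrochromone with a C7=C8 double bond. In its favour, ring A and the hindered alkyl aryl ether form in one event with chirality transfer, the silyl group is a masked C6 hydroxyl, and no carbohydrate protecting groups are needed. In convergence, and in avoiding any substitution at C5, it is stronger than the chosen route. Against it, the carbene lies next to the C4 carbonyl (carbonyl ylide formation and cyclisation to a furan compete) and an aryl ether oxygen is a weak ylide donor. The single controlling stereocentre at C8 is doubly activated and can ionise under the basic, hot conditions that release the diazo group. After the key step three further oxidations must each be stereoselective: C–Si to C–OH, a face-selective epoxidation of C7=C8, and regioselective opening at C8. The 7′-benzyl ether of A3 must finally be hydrogenolysed beside two activated C–O bonds. The chosen strategy offers known reaction types throughout and a configuration that does not depend on one labile centre.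

Alternative 3: Ring B is built last. A diazo ketone on the ring B pyranone is irradiated, Wolff rearrangement gives a ketene at C7′, and a 6π-electrocyclisation onto the enol ether carbon C6′ followed by tautomerisation gives the 7′-phenol A4 (the 6,7-acetonide 8-O-MOM ether of the target). In its favour, the ether oxygen stays on C5 throughout, the alkyl aryl ether is never made by substitution or coupling, and the phenol appears free and regiochemically unambiguous. On the ether question it is stronger than the chosen route. Against it, the complete protected tetrahydrochromone is needed first, so the annulation of the ring A pyranone has to be solved anyway. A second pyranone bearing a diazoacetyl group and a β-alkoxyvinyl arm must then be built on a hindered secondary oxygen, which makes a long linear sequence after the stereocentres are set. The photolysis takes place in the presence of two 4-pyranone chromophores, which themselves photorearrange, and of an acid-labile enol ether. The chosen strategy offers a thermal key step that tolerates both pyranones and a much shorter path after the key bond formation.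

Key step: step 19

Remark: phenyl 1-thio-β-D-galactopyranoside 1 is taken as the commercial entry into the D-galactose series, and lactol 5 is used as its anomeric mixture.

## Route

Step 1
Reactants: 1 phenyl 1-thio-β-D-galactopyranoside
Product: 2 phenyl 6-O-(tert-butyldiphenylsilyl)-1-thio-β-D-galactopyranoside
Conditions: TBDPSCl, imidazole, DMF, 0 °C → rt
Reagents that add atoms: tert-butyl(chloro)diphenylsilane, CC(C)(C)[Si](Cl)(c1ccccc1)c1ccccc1
Why: Silylation with the bulky chlorosilane is selective for the primary O6 of the tetraol; TBDPS is chosen because it does not migrate to the neighbouring alkoxide set free in step 5.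

Step 2
Reactants: 2 phenyl 6-O-TBDPS-1-thio-β-D-galactopyranoside
Product: 3 phenyl 6-O-(tert-butyldiphenylsilyl)-3,4-O-isopropylidene-1-thio-β-D-galactopyranoside
Conditions: Me2C(OMe)2, CSA (cat.), acetone, rt; Et3N
Reagents that add atoms: 2,2-dimethoxypropane, COC(C)(C)OC
Why: Acid-catalysed transketalisation takes the only cis-vicinal diol (O3/O4) into a five-membered acetonide and leaves O2 as the single free hydroxyl.

Step 3
Reactants: 3 phenyl 6-O-TBDPS-3,4-O-isopropylidene-1-thio-β-D-galactopyranoside
Product: 4 phenyl 6-O-(tert-butyldiphenylsilyl)-3,4-O-isopropylidene-2-O-(triisopropylsilyl)-1-thio-β-D-galactopyranoside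
Conditions: iPr3SiOTf, 2,6-lutidine, CH2Cl2, 0 °C → rt
Reagents that add atoms: triisopropylsilyl trifluoromethanesulfonate, CC(C)[Si](OS(=O)(=O)C(F)(F)F)(C(C)C)C(C)C
Why: Silyl triflate with a hindered pyridine base silylates the remaining equatorial hydroxyl; TIPS is the temporary mask of the future C5 oxygen because it resists ylide, buffered fluoride and titanium methylidene and is the silyl group least prone to shift onto a lactol alkoxide.

Step 4
Reactants: 4 phenyl 6-O-TBDPS-3,4-O-isopropylidene-2-O-TIPS-1-thio-β-D-galactopyranoside
Product: 5 6-O-(tert-butyldiphenylsilyl)-3,4-O-isopropylidene-2-O-(triisopropylsilyl)-D-galactopyranose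
Conditions: NBS, acetone/H2O (9:1), −15 → 0 °C; aq. NaHCO3/Na2S2O3
Reagents that add atoms: water, O
Why: Bromination at sulfur turns the thiophenyl group into a leaving group and water captures the oxocarbenium ion (thioglycoside hydrolysis); silyl ethers and the acetonide are stable under these cold, briefly acidic conditions.

Step 5
Reactants: 5 6-O-TBDPS-3,4-O-isopropylidene-2-O-TIPS-D-galactopyranose
Product: 6 7-O-(tert-butyldiphenylsilyl)-1,2-dideoxy-4,5-O-isopropylidene-3-O-(triisopropylsilyl)-D-galacto-hept-1-enitol
Conditions: Ph3PCH3Br, KN(SiMe3)2, THF, 0 °C; then 5, 0 → 45 °C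
Reagents that add atoms: methyltriphenylphosphonium bromide, C[P+](c1ccccc1)(c1ccccc1)c1ccccc1.[Br-]
Why: Wittig methylenation of the hydroxy aldehyde in equilibrium with the lactol turns C1 into the vinyl group and frees O5. The aldehyde is the only carbonyl group present and no stereocentre is touched.

Step 6
Reactants: 6 7-O-TBDPS-1,2-dideoxy-4,5-O-isopropylidene-3-O-TIPS-D-galacto-hept-1-enitol
Product: 7 7-O-(tert-butyldiphenylsilyl)-1,2-dideoxy-4,5-O-isopropylidene-6-O-(methoxymethyl)-3-O-(triisopropylsilyl)-D-galacto-hept-1-enitol
Conditions: MOMCl, iPr2NEt, Bu4NI (cat.), CH2Cl2, 40 °C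
Reagents that add atoms: chloromethyl methyl ether, COCCl
Why: O-alkylation of the only free hydroxyl with the chloromethyl ether under amine base installs the C8 protecting group, which is inert to the later fluoride, oxidation, titanium, rhodium and ruthenium steps.

Step 7
Reactants: 7 7-O-TBDPS-1,2-dideoxy-4,5-O-isopropylidene-6-O-MOM-3-O-TIPS-D-galacto-hept-1-enitol
Product: 8 1,2-dideoxy-4,5-O-isopropylidene-6-O-(methoxymethyl)-3-O-(triisopropylsilyl)-D-galacto-hept-1-enitol
Conditions: Bu4NF/AcOH (1:1), DMF, rt
Reagents that add atoms: none
Why: Under acetic acid-buffered fluoride the unhindered primary TBDPS ether is cleaved while the secondary TIPS ether, flanked by the vinyl group and the dioxolane, stays.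

Step 8
Reactants: 8 1,2-dideoxy-4,5-O-isopropylidene-6-O-MOM-3-O-TIPS-D-galacto-hept-1-enitol
Product: 10 6,7-dideoxy-3,4-O-isopropylidene-2-O-(methoxymethyl)-5-O-(triisopropylsilyl)-L-galacto-hept-6-enonic acid, via aldehyde 9 (not isolated)
Conditions: TEMPO (cat.), PhI(OAc)2, MeCN/H2O (1:1), rt
Reagents that add atoms: water, O
Why: Oxoammonium oxidation of the primary alcohol gives the aldehyde, whose hydrate is oxidised on to the acid in the aqueous medium. The near-neutral conditions do not epimerise the α-alkoxy centre or touch the alkene.

Step 9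
Reactants: 10 6,7-dideoxy-3,4-O-isopropylidene-2-O-MOM-5-O-TIPS-L-galacto-hept-6-enonic acid
Product: 11 methyl 6,7-dideoxy-3,4-O-isopropylidene-2-O-(methoxymethyl)-5-O-(triisopropylsilyl)-L-galacto-hept-6-enonate
Conditions: MeI, K2CO3, DMF, rt
Reagents that add atoms: iodomethane, CI
Why: SN2 O-methylation of the carboxylate; carbonate is too weak a base to enolise the α-alkoxy ester.

Step 10
Reactants: 11 methyl 6,7-dideoxy-3,4-O-isopropylidene-2-O-MOM-5-O-TIPS-L-galacto-hept-6-enonate
Product: 12 1,2,8-trideoxy-4,5-O-isopropylidene-6-O-(methoxymethyl)-7-O-methyl-3-O-(triisopropylsilyl)-D-galacto-octa-1,7-dienitol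
Conditions: Cp2TiMe2, toluene, 70 °C, dark; filtration through basic Al2O3
Reagents that add atoms: dimethyltitanocene Cp2Ti(CH3)2, [CH3-].[CH3-].[Ti+4].c1cc[cH-]c1.c1cc[cH-]c1
Why: Petasis methylenation: Cp2Ti=CH2 formed on heating converts the ester carbonyl into the 2-methoxy-1-alkene under non-acidic, non-enolising conditions. The step is placed before ring B is attached, so the ester is the only carbonyl group in the molecule.

Step 11
Reactants: 12 1,2,8-trideoxy-4,5-O-isopropylidene-6-O-MOM-7-O-methyl-3-O-TIPS-D-galacto-octa-1,7-dienitol
Product: 13 1,2,8-trideoxy-4,5-O-isopropylidene-6-O-(methoxymethyl)-7-O-methyl-D-galacto-octa-1,7-dienitol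
Conditions: Bu4NF, THF, rt → 40 °C; Et3N-treated silica
Reagents that add atoms: none
Why: Fluoride removes the last silyl ether under basic conditions that the enol ether tolerates; the alcohol is kept over base because acid would add the hydroxyl to the enol ether.

Step 12
Reactants: 13 1,2,8-trideoxy-4,5-O-isopropylidene-6-O-MOM-7-O-methyl-D-galacto-octa-1,7-dienitol
Product: 14 1,2,8-trideoxy-4,5-O-isopropylidene-3-O-(methoxycarbonyl)-6-O-(methoxymethyl)-7-O-methyl-D-galacto-octa-1,7-dienitol
Conditions: ClCO2Me, pyridine, DMAP (cat.), CH2Cl2, 0 °C
Reagents that add atoms: methyl chloroformate, COC(=O)Cl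
Why: Acylation of the vinyl carbinol gives the leaving group for the allylic substitution; the pyridine medium protects the enol ether.

Step 13
Reactants: 15 5-bromo-2,4-dihydroxyacetophenone; 16 ethyl 3-phenylpropanoate
Product: 18 6-bromo-7-hydroxy-2-(2-phenylethyl)-4H-chromen-4-one, via diketone 17 (not isolated)
Conditions: NaH, THF, 65 °C; aq. HCl; then H2SO4 (cat.), AcOH, 95 °C
Reagents that add atoms: none
Why: Claisen condensation of the acetophenone enolate (the phenols are carried as phenoxides) with the ester gives the 1,3-diketone. Acid then closes the pyranone by attack of the 2-hydroxyl on the enolised carbonyl and loss of water.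

Step 14
Reactants: 18 6-bromo-7-hydroxy-2-(2-phenylethyl)-4H-chromen-4-one
Product: 19 6-bromo-7-(methoxymethoxy)-2-(2-phenylethyl)-4H-chromen-4-one
Conditions: MOMCl, iPr2NEt, CH2Cl2, 0 °C → rt
Reagents that add atoms: chloromethyl methyl ether, COCCl
Why: O-alkylation of the acidic 7-hydroxyl; MOM is chosen so that it is removed together with the aliphatic acetals in the last step.

Step 15
Reactants: 19 6-bromo-7-(methoxymethoxy)-2-(2-phenylethyl)-4H-chromen-4-one
Product: 21 6-hydroxy-7-(methoxymethoxy)-2-(2-phenylethyl)-4H-chromen-4-one, via aryl boronate 20 (not isolated)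
Conditions: B2pin2, PdCl2(dppf) (5 mol %), KOAc, 1,4-dioxane, 85 °C; then NaBO3·4H2O, THF/H2O, rt
Reagents that add atoms: sodium perborate tetrahydrate NaBO3·4H2O (the new oxygen), [Na+].[Na+].O[B-]1(O)OO[B-](O)(O)OO1.O.O.O.O.O.O; bis(pinacolato)diboron (boron and pinacol of 20 only), CC1(C)OB(OC1(C)C)B1OC(C)(C)C(C)(C)O1
Why: Miyaura borylation of the aryl bromide followed by perborate oxidation of the C–B bond (aryl shift from boron to oxygen) replaces bromine by hydroxyl without exposing the chromone to hot hydroxide.

Step 16
Reactants: 14 allylic methyl carbonate; 21 6-hydroxy-7-(methoxymethoxy)-2-(2-phenylethyl)-4H-chromen-4-one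
Product: 22 1,2,8-trideoxy-4,5-O-isopropylidene-6-O-(methoxymethyl)-7-O-methyl-3-O-[7-(methoxymethoxy)-4-oxo-2-(2-phenylethyl)-4H-chromen-6-yl]-D-galacto-octa-1,7-dienitol
Conditions: 21, NaN(SiMe3)2, THF, 0 °C; RhCl(PPh3)3 (10 mol %), P(OMe)3 (40 mol %), 14, THF, 0 °C → rt; aq. NH4Cl
Reagents that add atoms: none
Why: Rhodium-catalysed allylic etherification of a secondary allylic carbonate with an ortho-substituted sodium aryloxide: ionisation with inversion gives a configurationally stable rhodium allyl that is attacked, again with inversion, at the carbon that carried the carbonate. The branched aryl ether therefore forms with net retention and the galacto configuration at the future C5 is kept; only the vinyl carbinol can ionise, so the enol ether and the acetals are untouched.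

Step 17
Reactants: 22 aryl ether diene
Product: 23 enol ether precursor 5-aryloxy-8a-methoxy-6,7-O-isopropylidene-8-O-(methoxymethyl)cyclohex-4a(8a)-ene (chromone numbering; aryl = 7-(methoxymethoxy)-4-oxo-2-(2-phenylethyl)-4H-chromen-6-yl; C5–C8 as in 29)
Conditions: second-generation Hoveyda–Grubbs catalyst RuCl2(H2IMes)(=CH-C6H4-2-OiPr) (10 mol %), toluene, 80 °C; Et3N-treated silica
Reagents that add atoms: none
Why: Ring-closing metathesis: the ruthenium carbene loads on the monosubstituted vinyl group and closes onto the 1,1-disubstituted enol ether, releasing ethene and forming the 1-methoxycyclohexene with the double bond fixed between C4a and C8a. No ketone or enolate at C8a is involved and no stereocentre is formed.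

Step 18
Reactants: 24 2,2,6-trimethyl-4H-1,3-dioxin-4-one
Product: 25 2,2-dimethyl-6-(2-phenylethyl)-4H-1,3-dioxin-4-one
Conditions: LiN(iPr)2, THF/DMPU, −78 °C; BnBr, −78 → −20 °C
Reagents that add atoms: benzyl bromide, BrCc1ccccc1
Why: Deprotonation of the 6-methyl group gives the extended lithium dienolate, which is alkylated at the exocyclic γ-carbon by the reactive benzylic halide (vinylogous enolate alkylation).

Step 19
Reactants: 23 enol ether precursor; 25 2,2-dimethyl-6-(2-phenylethyl)-4H-1,3-dioxin-4-one
Product: 28 protected target (6,7-O-isopropylidene-8,7′-bis-O-(methoxymethyl) derivative of 29), via acylketene 26 (not isolated), via cycloadduct 27 (not isolated)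
Conditions: 25 (3 equiv, slow addition), 4 Å MS, toluene, 110 °C; then PPTS (0.2 equiv), toluene, 60 °C
Reagents that add atoms: none
Why: Heating 25 in toluene causes cycloreversion with extrusion of acetone and sets free acylketene 26, an electron-poor 1-oxadiene with a strongly electrophilic central ketene carbon. The enol ether of 23 adds across it in a hetero-[4+2] cycloaddition; the closest known reaction type is the thermolysis of 1,3-dioxin-4-ones in the presence of enol ethers, which gives 2-alkoxy-2,3-dihydropyran-4-ones and, after loss of alcohol, 4-pyranones. The orientation follows from matching the electron-rich β-carbon of the enol ether (C4a) with the ketene carbon (the future C4), which places the acyl oxygen (the future O1) on C8a. The pyranone ring is closed by the cycloaddition itself; should the reaction be stepwise, C-acylation at C4a comes first and the enolate oxygen then closes onto the C8a oxocarbenium ion in a 6-exo-trig fashion. The two centres created in ketal 27 (C4a, C8a) are uncontrolled and need no control, since both become sp2 when pyridinium p-toluenesulfonate ionises the ketal at C8a (methoxy leaves as methanol, cation stabilised by O1) and the C4a proton is lost. The selectivity the step needs is loss of the methoxy group from C8a and not of the better leaving aryloxide from C5; it is secured because the elimination runs through acid-catalysed ketal ionisation, so no enolate across C4–C4a that could expel the C5 substituent is generated. Chemoselectivity rests on the substrate: every hydroxyl is an acetal, so the ketene meets no O–H nucleophile, ring B is inert to it, and slow addition of excess 25 offsets ketene dimerisation. C5–C8 take no part and are carried through unchanged.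

Step 20
Reactants: 28 protected target
Product: 29 (5S,6S,7R,8S)-6,7,8-trihydroxy-5-{[7-hydroxy-4-oxo-2-(2-phenylethyl)-4H-chromen-6-yl]oxy}-2-(2-phenylethyl)-5,6,7,8-tetrahydro-4H-chromen-4-one
Conditions: aq. HCl (3 M)/THF (1:2), 45 °C
Reagents that add atoms: none
Why: Acid hydrolysis of the three acetals; the acetonide and the aryl MOM ether go first and the aliphatic MOM ether last. With C4a sp2 there is no β-elimination path for the C5 aryloxide, and no stereocentre is touched.

## Compound list

1 | phenyl 1-thio-β-D-galactopyranoside | OC[C@H]1O[C@@H](Sc2ccccc2)[C@H](O)[C@@H](O)[C@H]1O | starting material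
2 | phenyl 6-O-(tert-butyldiphenylsilyl)-1-thio-β-D-galactopyranoside | CC(C)(C)[Si](OC[C@H]1O[C@@H](Sc2ccccc2)[C@H](O)[C@@H](O)[C@H]1O)(c1ccccc1)c1ccccc1 | intermediate
3 | phenyl 6-O-(tert-butyldiphenylsilyl)-3,4-O-isopropylidene-1-thio-β-D-galactopyranoside | CC(C)(C)[Si](OC[C@H]1O[C@@H](Sc2ccccc2)[C@H](O)[C@@H](OC(C)(C)O2)[C@H]12)(c1ccccc1)c1ccccc1 | intermediate
4 | phenyl 6-O-(tert-butyldiphenylsilyl)-3,4-O-isopropylidene-2-O-(triisopropylsilyl)-1-thio-β-D-galactopyranoside | CC(C)(C)[Si](OC[C@H]1O[C@@H](Sc2ccccc2)[C@H](O[Si](C(C)C)(C(C)C)C(C)C)[C@@H](OC(C)(C)O2)[C@H]12)(c1ccccc1)c1ccccc1 | intermediate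
5 | 6-O-(tert-butyldiphenylsilyl)-3,4-O-isopropylidene-2-O-(triisopropylsilyl)-D-galactopyranose (anomeric mixture) | CC(C)(C)[Si](OC[C@H]1OC(O)[C@H](O[Si](C(C)C)(C(C)C)C(C)C)[C@@H](OC(C)(C)O2)[C@H]12)(c1ccccc1)c1ccccc1 | intermediate
6 | 7-O-(tert-butyldiphenylsilyl)-1,2-dideoxy-4,5-O-isopropylidene-3-O-(triisopropylsilyl)-D-galacto-hept-1-enitol (6-OH free) | C=C[C@H](O[Si](C(C)C)(C(C)C)C(C)C)[C@@H](OC(C)(C)O1)[C@@H]1[C@@H](CO[Si](c1ccccc1)(c1ccccc1)C(C)(C)C)O | intermediate
7 | 7-O-(tert-butyldiphenylsilyl)-1,2-dideoxy-4,5-O-isopropylidene-6-O-(methoxymethyl)-3-O-(triisopropylsilyl)-D-galacto-hept-1-enitol | C=C[C@H](O[Si](C(C)C)(C(C)C)C(C)C)[C@@H](OC(C)(C)O1)[C@@H]1[C@@H](CO[Si](c1ccccc1)(c1ccccc1)C(C)(C)C)OCOC | intermediate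
8 | 1,2-dideoxy-4,5-O-isopropylidene-6-O-(methoxymethyl)-3-O-(triisopropylsilyl)-D-galacto-hept-1-enitol (7-OH free) | C=C[C@H](O[Si](C(C)C)(C(C)C)C(C)C)[C@@H](OC(C)(C)O1)[C@@H]1[C@@H](CO)OCOC | intermediate
9 | 6,7-dideoxy-3,4-O-isopropylidene-2-O-(methoxymethyl)-5-O-(triisopropylsilyl)-aldehydo-L-galacto-hept-6-enose | C=C[C@H](O[Si](C(C)C)(C(C)C)C(C)C)[C@@H](OC(C)(C)O1)[C@@H]1[C@@H](C=O)OCOC | intermediate
10 | 6,7-dideoxy-3,4-O-isopropylidene-2-O-(methoxymethyl)-5-O-(triisopropylsilyl)-L-galacto-hept-6-enonic acid | C=C[C@H](O[Si](C(C)C)(C(C)C)C(C)C)[C@@H](OC(C)(C)O1)[C@@H]1[C@@H](C(=O)O)OCOC | intermediate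
11 | methyl 6,7-dideoxy-3,4-O-isopropylidene-2-O-(methoxymethyl)-5-O-(triisopropylsilyl)-L-galacto-hept-6-enonate | C=C[C@H](O[Si](C(C)C)(C(C)C)C(C)C)[C@@H](OC(C)(C)O1)[C@@H]1[C@@H](C(=O)OC)OCOC | intermediate
12 | 1,2,8-trideoxy-4,5-O-isopropylidene-6-O-(methoxymethyl)-7-O-methyl-3-O-(triisopropylsilyl)-D-galacto-octa-1,7-dienitol (C3–C6 = C2–C5 of D-galactose) | C=C[C@H](O[Si](C(C)C)(C(C)C)C(C)C)[C@@H](OC(C)(C)O1)[C@@H]1[C@@H](C(=C)OC)OCOC | intermediate
13 | 1,2,8-trideoxy-4,5-O-isopropylidene-6-O-(methoxymethyl)-7-O-methyl-D-galacto-octa-1,7-dienitol (3-OH free) | C=C[C@H](O)[C@@H](OC(C)(C)O1)[C@@H]1[C@@H](C(=C)OC)OCOC | intermediate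
14 | 1,2,8-trideoxy-4,5-O-isopropylidene-3-O-(methoxycarbonyl)-6-O-(methoxymethyl)-7-O-methyl-D-galacto-octa-1,7-dienitol | C=C[C@H](OC(=O)OC)[C@@H](OC(C)(C)O1)[C@@H]1[C@@H](C(=C)OC)OCOC | intermediate
15 | 5-bromo-2,4-dihydroxyacetophenone | CC(=O)c1cc(Br)c(O)cc1O | starting material
16 | ethyl 3-phenylpropanoate | CCOC(=O)CCc1ccccc1 | starting material
17 | 1-(5-bromo-2,4-dihydroxyphenyl)-5-phenylpentane-1,3-dione | O=C(CC(=O)CCc1ccccc1)c1cc(Br)c(O)cc1O | intermediate
18 | 6-bromo-7-hydroxy-2-(2-phenylethyl)-4H-chromen-4-one | O=c1cc(CCc2ccccc2)oc2cc(O)c(Br)cc12 | intermediate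
19 | 6-bromo-7-(methoxymethoxy)-2-(2-phenylethyl)-4H-chromen-4-one | COCOc1cc2oc(CCc3ccccc3)cc(=O)c2cc1Br | intermediate
20 | 7-(methoxymethoxy)-2-(2-phenylethyl)-6-(4,4,5,5-tetramethyl-1,3,2-dioxaborolan-2-yl)-4H-chromen-4-one | COCOc1cc2oc(CCc3ccccc3)cc(=O)c2cc1B1OC(C)(C)C(C)(C)O1 | intermediate
21 | 6-hydroxy-7-(methoxymethoxy)-2-(2-phenylethyl)-4H-chromen-4-one | COCOc1cc2oc(CCc3ccccc3)cc(=O)c2cc1O | intermediate
22 | 1,2,8-trideoxy-4,5-O-isopropylidene-6-O-(methoxymethyl)-7-O-methyl-3-O-[7-(methoxymethoxy)-4-oxo-2-(2-phenylethyl)-4H-chromen-6-yl]-D-galacto-octa-1,7-dienitol | C=C[C@H](Oc1cc2c(=O)cc(CCc3ccccc3)oc2cc1OCOC)[C@@H](OC(C)(C)O1)[C@@H]1[C@@H](C(=C)OC)OCOC | intermediate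
23 | enol ether precursor: 1-methoxycyclohexene, C8a(OMe)=C4a, with 5-O-aryl (aryl = 7-(methoxymethoxy)-4-oxo-2-(2-phenylethyl)-4H-chromen-6-yl), 6,7-O-isopropylidene and 8-O-methoxymethyl groups; C5–C8 as in 29 (5,6-trans, 6,7-cis, 7,8-trans) | COC1=C[C@H](Oc2cc3c(=O)cc(CCc4ccccc4)oc3cc2OCOC)[C@@H](OC(C)(C)O2)[C@@H]2[C@@H]1OCOC | intermediate
24 | 2,2,6-trimethyl-4H-1,3-dioxin-4-one | CC1=CC(=O)OC(C)(C)O1 | starting material
25 | 2,2-dimethyl-6-(2-phenylethyl)-4H-1,3-dioxin-4-one | CC1(C)OC(CCc2ccccc2)=CC(=O)O1 | intermediate
26 | 3-oxo-5-phenylpent-1-en-1-one (acylketene) | O=C=CC(=O)CCc1ccccc1 | intermediate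
27 | cycloadduct: 8a-methoxy-4a,5,6,7,8,8a-hexahydro-4H-chromen-4-one carrying the substituents of 28 (C4a and C8a undefined) | O=C1C=C(CCc2ccccc2)OC2(OC)C1[C@H](Oc1cc3c(=O)cc(CCc4ccccc4)oc3cc1OCOC)[C@@H](OC(C)(C)O3)[C@@H]3[C@@H]2OCOC | intermediate
28 | protected target: 6,7-O-isopropylidene-8,7′-bis-O-(methoxymethyl) derivative of 29 | O=c1cc(CCc2ccccc2)oc2c1[C@H](Oc1cc3c(=O)cc(CCc4ccccc4)oc3cc1OCOC)[C@@H](OC(C)(C)O3)[C@@H]3[C@@H]2OCOC | intermediate
29 | (5S,6S,7R,8S)-6,7,8-trihydroxy-5-{[7-hydroxy-4-oxo-2-(2-phenylethyl)-4H-chromen-6-yl]oxy}-2-(2-phenylethyl)-5,6,7,8-tetrahydro-4H-chromen-4-one (CNP0248258.1) | O=c1cc(CCc2ccccc2)oc2c1[C@H](Oc1cc3c(=O)cc(CCc4ccccc4)oc3cc1O)[C@@H](O)[C@@H](O)[C@@H]2O | target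

## Step count and least certain steps

Total step count: 20. Longest linear sequence: 16 steps (steps 1–12, 16, 17, 19, 20). The phenol arm (steps 13–15) and the dioxinone (step 18) are side branches.

Step 19 (key step). The hindered, trisubstituted enol ether may add the ketene too slowly, so that the ketene is consumed by dimerisation. Traces of acid (for example β-keto acid from ketene and moisture) may ionise the vinylogous acetal C5–OAr of 23 before the cycloaddition. In the elimination, the aryloxy group may be lost in competition with the methoxy group. Fallback, from 12 back to 28, with the annulation carried out before the ether is made: ring-closing metathesis of 12 (same ruthenium catalyst, toluene, 80 °C) should give the 5-O-triisopropylsilyl analogue of the enol ether precursor F1. Annulation with 25 as in step 19, now without any ionisable aryloxy group, should give 6,7-O-isopropylidene-8-O-(methoxymethyl)-5-O-(triisopropylsilyl)tetrahydrochromone F2. Bu4NF/AcOH should free the C5 alcohol F3, and Cl3CCN with catalytic DBU should convert it into the C5 trichloroacetimidate F4. TMSOTf-catalysed substitution with phenol 21 at −40 °C should then give 28. The phenol is expected to attack the C5 cation (stabilised by O1 through C4a=C8a) on the face opposite the cis-fused acetonide, which is the 5,6-trans arrangement required.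

Step 16. Ionisation of the hindered carbonate, which has an oxygen on the neighbouring carbon, may be slow. The rhodium allyl could then equilibrate, with erosion of branched selectivity or of configuration, or the methoxycarbonyl group could be transferred to the aryloxide. Fallback, from 13 back to 22, with the C–O bond made from the other side: bromide 19 is converted by copper-catalysed halogen exchange (NaI, CuI, trans-N,N′-dimethylcyclohexane-1,2-diamine, 1,4-dioxane, 110 °C) into 6-iodo-7-(methoxymethoxy)-2-(2-phenylethyl)-4H-chromen-4-one F5. Alcohol 13 is then O-arylated with F5 in an Ullmann-type etherification (CuI, 3,4,7,8-tetramethyl-1,10-phenanthroline, Cs2CO3, toluene, 90 °C). The carbinol C–O bond is not broken, so the configuration is retained, and the basic medium suits the enol ether.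

Step 17. The catalyst may initiate at the enol ether and be trapped as an unreactive alkoxycarbene. Closure may be slow because both alkenes carry allylic oxygen substituents, and ruthenium hydrides may shift the double bonds. Fallback, from 13 back to 23, with ring closure before etherification: metathesis of the free allylic alcohol 13, whose hydroxyl assists the catalyst, should give the cyclic 5-hydroxy enol ether F6. Copper-catalysed O-arylation of F6 with iodide F5 (conditions as in the fallback for step 16) should then give 23.

Step 20. Under the acid needed for the aliphatic MOM ether, the C5–O bond may ionise, with loss of the aryloxy unit and dehydration of ring A towards the aromatic chromone. Fallback, from 28 back to 29 in two stages, the second by a non-hydrolytic cleavage: dilute acid (0.5 M HCl, THF/H2O, rt) should remove only the acetonide and the aryl MOM ether and give the 8-O-methoxymethyl ether of the target F7. The remaining MOM ether is then cleaved by thiol-assisted Lewis acid exchange (ZnBr2, n-PrSH, CH2Cl2, 0 °C).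

## Further compounds

F1 | step 19 | 5-O-triisopropylsilyl analogue of the enol ether precursor (1-methoxycyclohexene, 6,7-O-isopropylidene, 8-O-methoxymethyl) | COC1=C[C@H](O[Si](C(C)C)(C(C)C)C(C)C)[C@@H](OC(C)(C)O2)[C@@H]2[C@@H]1OCOC
F2 | step 19 | 6,7-O-isopropylidene-8-O-(methoxymethyl)-2-(2-phenylethyl)-5-O-(triisopropylsilyl)-5,6,7,8-tetrahydrochromone | O=c1cc(CCc2ccccc2)oc2c1[C@H](O[Si](C(C)C)(C(C)C)C(C)C)[C@@H](OC(C)(C)O3)[C@@H]3[C@@H]2OCOC
F3 | step 19 | 5-hydroxy-6,7-O-isopropylidene-8-O-(methoxymethyl)-2-(2-phenylethyl)-5,6,7,8-tetrahydrochromone | O=c1cc(CCc2ccccc2)oc2c1[C@H](O)[C@@H](OC(C)(C)O3)[C@@H]3[C@@H]2OCOC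
F4 | step 19 | C5 trichloroacetimidate of F3 | O=c1cc(CCc2ccccc2)oc2c1[C@H](OC(=N)C(Cl)(Cl)Cl)[C@@H](OC(C)(C)O3)[C@@H]3[C@@H]2OCOC
F5 | step 16 | 6-iodo-7-(methoxymethoxy)-2-(2-phenylethyl)-4H-chromen-4-one | COCOc1cc2oc(CCc3ccccc3)cc(=O)c2cc1I
F6 | step 17 | cyclic 5-hydroxy enol ether (1-methoxycyclohexene, 6,7-O-isopropylidene, 8-O-methoxymethyl) | COC1=C[C@H](O)[C@@H](OC(C)(C)O2)[C@@H]2[C@@H]1OCOC
F7 | step 20 | 8-O-methoxymethyl ether of the target | O=c1cc(CCc2ccccc2)oc2c1[C@H](Oc1cc3c(=O)cc(CCc4ccccc4)oc3cc1O)[C@@H](O)[C@@H](O)[C@@H]2OCOC
A1 | alternative 1 | spiro quinone monoketal (ring A as 8-oxocyclohexadiene, C5 spiro to the benzodioxole of ring B; racemic) | O=C1C=CC2(Oc3cc4c(=O)cc(CCc5ccccc5)oc4cc3O2)c2c1oc(CCc1ccccc1)cc2=O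
A2 | alternative 1 | 8-hydroxy-5-{[7-hydroxy-4-oxo-2-(2-phenylethyl)-4H-chromen-6-yl]oxy}-2-(2-phenylethyl)-4H-chromen-4-one | O=c1cc(CCc2ccccc2)oc2c(O)ccc(Oc3cc4c(=O)cc(CCc5ccccc5)oc4cc3O)c12
A3 | alternative 2 | trans-5-aryloxy-6-(isopropoxydimethylsilyl)-5,6-dihydro-2-(2-phenylethyl)chromone with C7=C8 (aryl = 7-benzyloxy-2-(2-phenylethyl)chromon-6-yl) | O=c1cc(CCc2ccccc2)oc2c1[C@H](Oc1cc3c(=O)cc(CCc4ccccc4)oc3cc1OCc1ccccc1)[C@@H]([Si](C)(C)OC(C)C)C=C2
A4 | alternative 3 | 6,7-O-isopropylidene-8-O-methoxymethyl ether of the target with free 7′-hydroxyl | O=c1cc(CCc2ccccc2)oc2c1[C@H](Oc1cc3c(=O)cc(CCc4ccccc4)oc3cc1O)[C@@H](OC(C)(C)O3)[C@@H]3[C@@H]2OCOC
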